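A small charge of partner caps a flask if each target takes one partner. Divide the rate at which target appears by the rate at which partner goes, and time drops out of the count.

| flask | substrate | partner | temperature | remark | time |
|---|---|---|---|---|---|
| south-east | 3.4 mM | 5 mM | 21 °C | run made earlier |  |
| north-west | 11 mM | 5 mM | 46 °C | run made earlier |  |
| north | 5 mM | 3.8 mM | 21 °C | run made earlier |  |
| Tuesday's | 5.0 mM | 5.00 mM | 55 °C |  | 2.5 min |
| Thursday's | 5.0 mM | 5.00 mM | 10 °C |  | 2.5 min |
| Sunday's | 10 mM | 1.50 mM | 25 °C |  | 2.5 min |
| Saturday's | 15 mM | 5.00 mM | 55 °C |  | 2.5 min |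
| Friday's | 5.0 mM | 5.00 mM | 25 °C |  | 2.5 min |

- south-east (time / min: target / %, substrate / %): 0.200: 28.5, 65.7; 0.417: 52.7, 40.3; 0.667: 68.6, 23.2; 1.33: 85.4, 5.0; 2.50: 90.0, 0.6
- north-west (time / s: target / %, substrate / %): 10.0: 37.2, 3.6; 15.0: 38.8, 0.8; 30.0: 38.2, 0.4; 50.0: 37.6, 0.5
- north (time / min: target / %, substrate / %): 0.200: 22.6, 65.2; 0.667: 54.4, 23.6; 1.33: 61.2, 5.3; 2.00: 62.1, 0.8; 2.50: 62.2, 0.7

(standard deviation of a reading: 0.5 percentage points)

- the flasks put in order of amount of target, in percent of the substrate charged, best first, at 2.5 min (Tuesday's / Thursday's / Sunday's / Saturday's / Friday's)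
- the amount of target, in percent of the substrate charged of the flask you put first, at 2.5 min
- the amount of target, in percent of the substrate charged of the flask you put last, at 2.5 min

- the numbers in the tables scatter by 0.5 percentage points (one standard deviation)

In the north run, with 0.760 partner per substrate, 81.8% of the partner charged ended as target. We call this the capture, target made per partner charged at the last reading. The south-east run, at 1.47 partner per substrate, reads 61.2%, lower than the north run, so in these two runs capture falls as partner per substrate rises.

That gives our bracket. From above, target cannot pass c(partner)/c(substrate), with partner as the limiting reagent: 15.0% in Sunday's and 33.3% in Saturday's. From below we have estimates, not strict bounds. Sunday's, at 25 °C, is leaner than the north run at 21 °C, so we multiply its ceiling by the north capture and get 12.3%. Saturday's runs at 55 °C, beyond the 46 °C of the north-west run, so its estimate is weaker: with that run's last capture of 82.7% it comes to 27.6%. Tuesday's, Thursday's and Friday's have 1.00 partner per substrate, between the north and south-east runs. Those two runs were made at 21 °C, so they say little about Tuesday's at 55 °C or Thursday's at 10 °C, and we give those flasks no bracket. Friday's, at 25 °C, we estimate between 61.2% and 81.8%. The low end for Friday's is higher than Saturday's ceiling, and Saturday's estimate is higher than Sunday's ceiling. The ratio does not sort the upper flasks. For Friday's, a straight line between the two runs, our own step, tightens the estimate to 74.9%.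

The forecast gives Friday's > Thursday's > Tuesday's > Saturday's > Sunday's, with 78% (73% to 83%) first and 14.4% (13.5% to 15%) last, holding that “heat and high substrate hurt”. Both central numbers lie inside our brackets, and its top is higher than our line.

The flasks give Friday's > Thursday's > Tuesday's > Saturday's > Sunday's, with 74.3% in Friday's and 13.7% in Sunday's.

    substrate → open intermediate (k = 0.0530 s⁻¹, Ea = 71.0 kJ mol⁻¹)
    second intermediate → decomposed reagent (k = 0.0300 s⁻¹, Ea = 76.0 kJ mol⁻¹)
    open intermediate + second intermediate → target (k = 760 M⁻¹ s⁻¹, Ea = 40.0 kJ mol⁻¹)
    2 open intermediate → homo product (k = 710 M⁻¹ s⁻¹, Ea = 36.0 kJ mol⁻¹)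
    partner → second intermediate (k = 0.130 s⁻¹, Ea = 75.0 kJ mol⁻¹)
    (constants at 25 °C)

Sunday's thus reads a capture of 91.2%. The neighbour of Friday's with 1.2 mM of partner, 0.240 equiv, has a ceiling of 24.0% and, by the north capture, an estimated floor of 19.6%. That neighbour gives 20.9% of target, a capture of 87.0%, and at 2.50 min it holds 78.8% as homo product.

(The numbers in the tables stem from a simulated flask for substances that don't exist, noise included.)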